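**Retrosynthetic overview**

- Ring A rests on its 1,3-dioxygen pattern: free C2-OH, C4-OMe, unsubstituted C3 between them, C6-Me, and C1 carrying the depside carbonyl. It is built last by a Danheiser benzannulation of diazoketone 15 with methoxyacetylene 18, which forms C5-C6, C2-C3, C4-C5 and C1-C2. The ketene oxygen becomes C2-OH and the alkyne oxygen C4-OMe, so the two oxygens are differentiated by construction.
- Diazoketone 15 comes from methyl ketone 13 by detrifluoroacetylative diazo transfer. An acyl chloride/diazomethane route from a mesaconate is avoided because diazomethane would add as a dipole to the electron-poor C=C. Ketone 13 is the ester of B-C phenol 8 with (E)-3-methyl-4-oxopent-2-enoic acid 12, made by Wittig reaction of butane-2,3-dione.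
- Phenol 8 comes from a depside coupling of ring B acid 5 with ring C phenol 4, both made from methyl orsellinate 1 through the common ether 3.
- Ring order: rings B and C are bought as methyl orsellinate; ring A is the only ring formed, in the last step.

Key step: step 12

Assumption: the target has no stereocentre; the only stereo-element to control is the E geometry of the enoate carried from 11 to 15, which the ring closure needs.

**Route**

Step 1
Reactants: 1 methyl orsellinate (methyl 2,4-dihydroxy-6-methylbenzoate)
Product: 2 methyl 4-(benzyloxy)-2-hydroxy-6-methylbenzoate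
Conditions: BnBr (1.05 equiv), K2CO3 (1.1 equiv), acetone, reflux
Reagents that add atoms: benzyl bromide, BrCc1ccccc1
Why: Williamson etherification that should go selectively at the 4-OH, because the 2-OH is tied up in a hydrogen bond to the ester carbonyl and is less acidic and less nucleophilic.

Step 2
Reactants: 2 methyl 4-(benzyloxy)-2-hydroxy-6-methylbenzoate
Product: 3 methyl 4-(benzyloxy)-2-methoxy-6-methylbenzoate
Conditions: MeI (3 equiv), K2CO3 (3 equiv), DMF, 50 °C
Reagents that add atoms: iodomethane, CI
Why: Williamson methylation of the chelated phenol, which excess base and alkylating agent in a dipolar solvent should drive to completion.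

Step 3
Reactants: 3 methyl 4-(benzyloxy)-2-methoxy-6-methylbenzoate
Product: 4 methyl 4-hydroxy-2-methoxy-6-methylbenzoate (ring C phenol)
Conditions: H2 (1 atm), Pd/C (10% palladium metal on carbon), EtOAc/MeOH, rt
Reagents that add atoms: none
Why: Catalytic hydrogenolysis of the benzyl aryl ether, which leaves the methyl ester and methyl ether untouched.

Step 4
Reactants: 3 methyl 4-(benzyloxy)-2-methoxy-6-methylbenzoate
Product: 5 4-(benzyloxy)-2-methoxy-6-methylbenzoic acid (ring B acid)
Conditions: KOH (5 equiv), DMSO/H2O 4:1, 90 °C; then aq HCl to pH 2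
Reagents that add atoms: potassium hydroxide, [K+].[OH-] (the hydroxide oxygen becomes the carboxyl OH)
Why: Saponification of the di-ortho-substituted benzoate needs poorly solvated hydroxide in DMSO and heat, conditions under which the benzyl and methyl ethers are inert.

Step 5
Reactants: 5 4-(benzyloxy)-2-methoxy-6-methylbenzoic acid; 4 methyl 4-hydroxy-2-methoxy-6-methylbenzoate
Product: 7 methyl 4-{[4-(benzyloxy)-2-methoxy-6-methylbenzoyl]oxy}-2-methoxy-6-methylbenzoate (B-C benzyl ether), via mixed trifluoroacetic anhydride 6 (not isolated)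
Conditions: (CF3CO)2O (3 equiv), toluene, 0 °C to rt
Reagents that add atoms: trifluoroacetic anhydride, O=C(OC(=O)C(F)(F)F)C(F)(F)F (its trifluoroacetyl group stays only in intermediate 6; no atom of it remains in 7)
Why: Depside esterification through the mixed anhydride, in which the electron-rich hindered aroyl group is transferred to the phenol by an acylium-like pathway, a standard way to make di-ortho-substituted aryl benzoates.

Step 6
Reactants: 7 B-C benzyl ether
Product: 8 methyl 4-[(4-hydroxy-2-methoxy-6-methylbenzoyl)oxy]-2-methoxy-6-methylbenzoate (B-C phenol)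
Conditions: H2 (1 atm), Pd/C (10% palladium metal on carbon), EtOAc, rt
Reagents that add atoms: none
Why: Hydrogenolysis of the benzyl ether, to which the aryl ester and methyl ester are stable.

Step 7
Reactants: 9 butane-2,3-dione (2 equiv); 10 tert-butyl (triphenylphosphoranylidene)acetate
Product: 11 tert-butyl (E)-3-methyl-4-oxopent-2-enoate
Conditions: CH2Cl2, rt; chromatography
Reagents that add atoms: none
Why: Wittig olefination of the activated 1,2-diketone with a stabilised ylide, which should stop after one carbonyl because the remaining ketone is conjugated and hindered, and should favour the E alkene with the ester trans to the acetyl group.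

Step 8
Reactants: 11 tert-butyl (E)-3-methyl-4-oxopent-2-enoate
Product: 12 (E)-3-methyl-4-oxopent-2-enoic acid
Conditions: CF3CO2H/CH2Cl2 1:3, 0 °C to rt; evaporate
Reagents that add atoms: none
Why: Acidolysis of the tert-butyl ester by alkyl-oxygen cleavage with loss of isobutene, mild enough to keep the E enone.

Step 9
Reactants: 8 B-C phenol; 12 (E)-3-methyl-4-oxopent-2-enoic acid
Product: 13 3-methoxy-4-{[3-methoxy-4-(methoxycarbonyl)-5-methylphenoxy]carbonyl}-5-methylphenyl (E)-3-methyl-4-oxopent-2-enoate (B-C aryl keto-enoate)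
Conditions: DCC (1.1 equiv), DMAP (0.1 equiv), CH2Cl2, 0 °C to rt
Reagents that add atoms: none
Why: Steglich esterification of an unhindered enoic acid with the only free phenol of 8, run cold with catalytic DMAP so that acyl transfer outruns conjugate addition to the C=C.

Step 10
Reactants: 13 B-C aryl keto-enoate
Product: 15 3-methoxy-4-{[3-methoxy-4-(methoxycarbonyl)-5-methylphenoxy]carbonyl}-5-methylphenyl (E)-5-diazo-3-methyl-4-oxopent-2-enoate (B-C aryl diazoketone), via trifluoroacetyl diketone 14 (not isolated)
Conditions: LiN(SiMe3)2 (1.1 equiv), THF, −78 °C; CF3CO2CH2CF3 (1.2 equiv), −78 °C; 5% aq HCl work-up; then MsN3 (1.5 equiv), Et3N (1.5 equiv), H2O (1 equiv), MeCN, rt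
Reagents that add atoms: 2,2,2-trifluoroethyl trifluoroacetate, FC(F)(F)COC(=O)C(F)(F)F (trifluoroacetyl group of intermediate 14 only); methanesulfonyl azide, CS(=O)(=O)N=[N+]=[N-] (the two diazo nitrogens of 15)
Why: Detrifluoroacetylative diazo transfer, in which kinetic enolisation of the methyl ketone at −78 °C and Claisen trifluoroacetylation give diketone 14, and Regitz-type transfer from MsN3 with loss of the trifluoroacetyl group gives the diazoketone without exposing the enoate C=C to diazomethane, while the hindered benzoate esters are not touched by the bulky amide base.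

Step 11
Reactants: 16 chloroacetaldehyde dimethyl acetal
Product: 18 methoxyacetylene, via sodium methoxyacetylide 17 (not isolated)
Conditions: NaNH2 (3 equiv), liquid NH3, −33 °C; evaporate NH3; cold saturated aq NaCl, distil (bp about 23 °C) into a −78 °C trap; use as a cold solution in ClCH2CH2Cl
Reagents that add atoms: sodium amide, [Na+].[NH2-] (its sodium stays only in intermediate 17; no atom of it remains in 18)
Why: Twofold base-induced elimination of methanol and HCl from the chloroacetal gives the ynol ether, held as its acetylide 17 by the third equivalent of amide and released by protonation with cold brine.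

Step 12
Reactants: 15 B-C aryl diazoketone; 18 methoxyacetylene (5 equiv)
Product: 22 methyl 4-[(4-{[2-hydroxy-4-methoxy-6-methylbenzoyl]oxy}-2-methoxy-6-methylbenzoyl)oxy]-2-methoxy-6-methylbenzoate (target CNP0362907.0), via vinylketene 19 (not isolated), via vinylcyclobutenone 20 (not isolated), via dienylketene 21 (not isolated)
Conditions: ClCH2CH2Cl (0.05 M), degassed, sealed Pyrex tube, LED about 400 nm, 15 °C until the diazo compound is consumed; then 80 °C in the dark
Reagents that add atoms: none
Why: Excitation of the diazoketone expels N2 and the alkenyl carbon C6 shifts to the former diazo carbon C5 (Wolff rearrangement) to give vinylketene 19, whose ketene C=C adds the ynol ether in a (2+2) cycloaddition (C2-C3 and C4-C5) to 3-methoxy-4-vinylcyclobutenone 20, which opens on heating by reversible four-electron electrocyclic ring opening to dienylketene 21. Ring A then closes by thermal disrotatory six-electron electrocyclisation of 21 (C1-C2) and the cyclohexadienone tautomerises to the phenol, so the former ketone oxygen becomes the C2 hydroxyl and the alkyne oxygen the C4 methyl ether. The closest known reaction type is the Danheiser benzannulation in its diazoketone variant with alkoxyacetylenes. No stereocentre remains, since the sp3 carbon of 20 is lost on ring opening. The step needs (2+2) regiochemistry, set by the polarisation of 18 (its unsubstituted nucleophilic carbon bonds to the electrophilic ketene carbonyl carbon), and it needs the E enoate, which keeps the aryl ester trans to the ketene so that it cannot close through the ester oxygen to a 2-pyranone and sits on the outside of the triene during ring closure. Light near 400 nm is absorbed by the diazo-enone chromophore but not by the aryl benzoate units, which avoids photo-Fries cleavage, and the excess alkyne should trap the ketene before the product phenol can.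

**Compound list**

1 | methyl orsellinate (methyl 2,4-dihydroxy-6-methylbenzoate) | COC(=O)c1c(C)cc(O)cc1O | starting material
2 | methyl 4-(benzyloxy)-2-hydroxy-6-methylbenzoate | COC(=O)c1c(C)cc(OCc2ccccc2)cc1O | intermediate
3 | methyl 4-(benzyloxy)-2-methoxy-6-methylbenzoate | COC(=O)c1c(C)cc(OCc2ccccc2)cc1OC | intermediate
4 | methyl 4-hydroxy-2-methoxy-6-methylbenzoate (ring C phenol) | COC(=O)c1c(C)cc(O)cc1OC | intermediate
5 | 4-(benzyloxy)-2-methoxy-6-methylbenzoic acid (ring B acid) | OC(=O)c1c(C)cc(OCc2ccccc2)cc1OC | intermediate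
6 | 4-(benzyloxy)-2-methoxy-6-methylbenzoic trifluoroacetic anhydride (not isolated) | FC(F)(F)C(=O)OC(=O)c1c(C)cc(OCc2ccccc2)cc1OC | intermediate
7 | methyl 4-{[4-(benzyloxy)-2-methoxy-6-methylbenzoyl]oxy}-2-methoxy-6-methylbenzoate (B-C benzyl ether) | COC(=O)c1c(C)cc(OC(=O)c2c(C)cc(OCc3ccccc3)cc2OC)cc1OC | intermediate
8 | methyl 4-[(4-hydroxy-2-methoxy-6-methylbenzoyl)oxy]-2-methoxy-6-methylbenzoate (B-C phenol) | COC(=O)c1c(C)cc(OC(=O)c2c(C)cc(O)cc2OC)cc1OC | intermediate
9 | butane-2,3-dione | CC(=O)C(C)=O | starting material
10 | tert-butyl (triphenylphosphoranylidene)acetate | CC(C)(C)OC(=O)C=P(c1ccccc1)(c1ccccc1)c1ccccc1 | starting material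
11 | tert-butyl (E)-3-methyl-4-oxopent-2-enoate | CC(=O)/C(C)=C/C(=O)OC(C)(C)C | intermediate
12 | (E)-3-methyl-4-oxopent-2-enoic acid | CC(=O)/C(C)=C/C(=O)O | intermediate
13 | B-C aryl (E)-3-methyl-4-oxopent-2-enoate | CC(=O)/C(C)=C/C(=O)Oc1cc(C)c(C(=O)Oc2cc(C)c(C(=O)OC)c(OC)c2)c(OC)c1 | intermediate
14 | B-C aryl (E)-7,7,7-trifluoro-3-methyl-4,6-dioxohept-2-enoate (trifluoroacetyl diketone, not isolated) | FC(F)(F)C(=O)CC(=O)/C(C)=C/C(=O)Oc1cc(C)c(C(=O)Oc2cc(C)c(C(=O)OC)c(OC)c2)c(OC)c1 | intermediate
15 | B-C aryl (E)-5-diazo-3-methyl-4-oxopent-2-enoate (key precursor) | [N-]=[N+]=CC(=O)/C(C)=C/C(=O)Oc1cc(C)c(C(=O)Oc2cc(C)c(C(=O)OC)c(OC)c2)c(OC)c1 | intermediate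
16 | chloroacetaldehyde dimethyl acetal | COC(CCl)OC | starting material
17 | sodium methoxyacetylide (not isolated) | [Na+].[C-]#COC | intermediate
18 | methoxyacetylene | COC#C | intermediate
19 | B-C aryl (E)-3-methyl-5-oxopenta-2,4-dienoate (vinylketene, not isolated) | O=C=C/C(C)=C/C(=O)Oc1cc(C)c(C(=O)Oc2cc(C)c(C(=O)OC)c(OC)c2)c(OC)c1 | intermediate
20 | B-C aryl (E)-3-(2-methoxy-4-oxocyclobut-2-en-1-yl)but-2-enoate (racemic vinylcyclobutenone, not isolated) | COC1=CC(=O)C1/C(C)=C/C(=O)Oc1cc(C)c(C(=O)Oc2cc(C)c(C(=O)OC)c(OC)c2)c(OC)c1 | intermediate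
21 | B-C aryl (2E,4E)-5-methoxy-3-methyl-7-oxohepta-2,4,6-trienoate (dienylketene, not isolated) | O=C=C/C(OC)=C\C(C)=C\C(=O)Oc1cc(C)c(C(=O)Oc2cc(C)c(C(=O)OC)c(OC)c2)c(OC)c1 | intermediate
22 | methyl 4-[(4-{[2-hydroxy-4-methoxy-6-methylbenzoyl]oxy}-2-methoxy-6-methylbenzoyl)oxy]-2-methoxy-6-methylbenzoate | COC(=O)c1c(C)cc(OC(=O)c2c(C)cc(OC(=O)c3c(C)cc(OC)cc3O)cc2OC)cc1OC | target

("B-C aryl" = 3-methoxy-4-{[3-methoxy-4-(methoxycarbonyl)-5-methylphenoxy]carbonyl}-5-methylphenyl.)

**Step count and risks**

Total step count: 12. Longest linear sequence: 8 steps (steps 1, 2, 4, 5, 6, 9, 10, 12).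

Steps most likely to fail:

1. Step 12. The ketene may be consumed by dimerisation or by the product phenol before it meets the alkyne. The enoate may photoisomerise to Z and then close through the ester oxygen. The cyclobutenone may not open and close cleanly on heating.
Fallback: ring A is attached by a third depside esterification; it sets out from 1 and comes back at 22. Selective 4-O-methylation of 1 (MeI 1 equiv, K2CO3, acetone) should give methyl 2-hydroxy-4-methoxy-6-methylbenzoate F1. Benzylation of the chelated phenol (BnBr, K2CO3, DMF, 70 °C) gives methyl 2-(benzyloxy)-4-methoxy-6-methylbenzoate F2. KOH in DMSO/H2O at 90 °C, then aq HCl, gives 2-(benzyloxy)-4-methoxy-6-methylbenzoic acid F3. (CF3CO)2O in toluene with phenol 8 couples through 2-(benzyloxy)-4-methoxy-6-methylbenzoic trifluoroacetic anhydride F4 to the O-benzyl tridepside F5. H2 over Pd/C in EtOAc removes the benzyl group and returns to 22.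

2. Step 10. The enolate or the amide base may attack the activated aryl enoate, deprotonation may compete at the C3 methyl, or the enolate may add in Michael fashion to a second molecule before it is trifluoroacetylated.
Fallback: the diazo group is installed before the aryl ester exists; it sets out from 12 (and 8) and comes back at 15. DCC/DMAP with 2-(trimethylsilyl)ethanol converts 12 into 2-(trimethylsilyl)ethyl (E)-3-methyl-4-oxopent-2-enoate F6. The same LiN(SiMe3)2/CF3CO2CH2CF3 sequence gives 2-(trimethylsilyl)ethyl (E)-7,7,7-trifluoro-3-methyl-4,6-dioxohept-2-enoate F7 (not isolated), and MsN3/Et3N/H2O in MeCN gives 2-(trimethylsilyl)ethyl (E)-5-diazo-3-methyl-4-oxopent-2-enoate F8. Bu4NF in THF at 0 °C should release (E)-5-diazo-3-methyl-4-oxopent-2-enoic acid F9, which is used at once. DCC/DMAP coupling with phenol 8 in CH2Cl2 at 0 °C returns to 15.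

3. Step 9. The phenol or DMAP may add in conjugate fashion to the doubly activated C=C of 12. Reversible addition may isomerise E to Z, after which the acid closes to a lactol. Rearrangement to the N-acylurea may outrun acyl transfer.
Fallback: the C=C is formed after the ester; it sets out from 8 and comes back at 13. Bromoacetyl bromide and pyridine in CH2Cl2 at 0 °C give the B-C aryl bromoacetate F10. PPh3 in toluene at rt gives the B-C aryl (triphenylphosphonio)acetate bromide F11. Aqueous Na2CO3/CH2Cl2 gives the stabilised ylide B-C aryl (triphenylphosphoranylidene)acetate F12. Wittig reaction of F12 with excess butane-2,3-dione 9 in CH2Cl2 at rt returns to 13.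

**Further compounds**

F1 | step 12 | methyl 2-hydroxy-4-methoxy-6-methylbenzoate | COC(=O)c1c(C)cc(OC)cc1O
F2 | step 12 | methyl 2-(benzyloxy)-4-methoxy-6-methylbenzoate | COC(=O)c1c(C)cc(OC)cc1OCc1ccccc1
F3 | step 12 | 2-(benzyloxy)-4-methoxy-6-methylbenzoic acid | OC(=O)c1c(C)cc(OC)cc1OCc1ccccc1
F4 | step 12 | 2-(benzyloxy)-4-methoxy-6-methylbenzoic trifluoroacetic anhydride (not isolated) | FC(F)(F)C(=O)OC(=O)c1c(C)cc(OC)cc1OCc1ccccc1
F5 | step 12 | methyl 4-[(4-{[2-(benzyloxy)-4-methoxy-6-methylbenzoyl]oxy}-2-methoxy-6-methylbenzoyl)oxy]-2-methoxy-6-methylbenzoate | COC(=O)c1c(C)cc(OC(=O)c2c(C)cc(OC(=O)c3c(C)cc(OC)cc3OCc4ccccc4)cc2OC)cc1OC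
F6 | step 10 | 2-(trimethylsilyl)ethyl (E)-3-methyl-4-oxopent-2-enoate | CC(=O)/C(C)=C/C(=O)OCC[Si](C)(C)C
F7 | step 10 | 2-(trimethylsilyl)ethyl (E)-7,7,7-trifluoro-3-methyl-4,6-dioxohept-2-enoate (not isolated) | FC(F)(F)C(=O)CC(=O)/C(C)=C/C(=O)OCC[Si](C)(C)C
F8 | step 10 | 2-(trimethylsilyl)ethyl (E)-5-diazo-3-methyl-4-oxopent-2-enoate | [N-]=[N+]=CC(=O)/C(C)=C/C(=O)OCC[Si](C)(C)C
F9 | step 10 | (E)-5-diazo-3-methyl-4-oxopent-2-enoic acid | [N-]=[N+]=CC(=O)/C(C)=C/C(=O)O
F10 | step 9 | B-C aryl bromoacetate | BrCC(=O)Oc1cc(C)c(C(=O)Oc2cc(C)c(C(=O)OC)c(OC)c2)c(OC)c1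
F11 | step 9 | B-C aryl (triphenylphosphonio)acetate bromide | [Br-].O=C(C[P+](c1ccccc1)(c1ccccc1)c1ccccc1)Oc1cc(C)c(C(=O)Oc2cc(C)c(C(=O)OC)c(OC)c2)c(OC)c1
F12 | step 9 | B-C aryl (triphenylphosphoranylidene)acetate | O=C(C=P(c1ccccc1)(c1ccccc1)c1ccccc1)Oc1cc(C)c(C(=O)Oc2cc(C)c(C(=O)OC)c(OC)c2)c(OC)c1
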